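I will reckon these flasks by one ratio, with the coupling partner frozen at a single value.

    coupling partner + catalyst + left-handed substrate → catalyst + left-handed product (k1 = 290 /M²/min)
    coupling partner + catalyst + right-handed substrate → catalyst + right-handed product (k2 = 120 /M²/min)
    left-handed substrate ⇌ right-handed substrate (k3 = 0.0069 /min)

common to all: left-handed substrate 0.13 M; catalyst 0.13 mM; right-handed substrate 0.13 M; time 15 h
- autumn: coupling partner 0.330 M
- winter: coupling partner 0.810 M

- which of these there is most of at the end, counted by the substrate in it, autumn (right-handed product / right-handed substrate / left-handed substrate / left-handed product)
- which of these there is most of at the end, counted by the substrate in it, winter (right-handed product / right-handed substrate / left-handed substrate / left-handed product)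
- amount of the one of these that there is most of at the end, in percent of the left-handed substrate and right-handed substrate together charged, autumn
- amount of the one of these that there is most of at the end, in percent of the left-handed substrate and right-handed substrate together charged, winter

- catalyst is single-handed; left-handed substrate and right-handed substrate are mirror images of each other, charged as a racemate, each of them at the stated concentration
- run time (autumn): 15 h

The catalyst is regenerated in both couplings, so c(catalyst) stays at its charge. I freeze c(coupling partner) at its value halfway through, the charge less 0.13 M: 0.200 M in autumn and 0.680 M in winter. Each coupling then becomes pseudo-first-order, with constants kL and kR, the third-order constant times both frozen concentrations.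

Now the ladder of half-lives. In winter the coupling of left-handed substrate has a half-life of 0.451 h, and the coupling of right-handed substrate one of 1.09 h. Both are shorter than the 1.7 h of racemisation, forward step alone, so in winter coupling outruns the refilling of the substrate pools. In autumn the left-handed coupling takes 1.53 h, close to racemisation. The right-handed coupling takes 3.70 h, so in autumn this coupling takes longer than racemisation, and part of the right-handed substrate leaves through the left-handed channel.

With racemisation constant r, I integrate both linear rate laws until the substrate is consumed. This gives the product ratio ρ, left-handed product over right-handed product: ρ = kL(kR + 2r) / [kR(kL + 2r)]. It is 1.92 in autumn and 1.50 in winter. So I expect left-handed product to lead in autumn at 65.7 %, and left-handed product to lead in winter at 59.9 %.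

The forecast names left-handed product and left-handed product, at 60.5 % in autumn and 60 % in winter, with “the lower autumn conversion offset by more effective racemisation at lower coupling-partner concentration”. I differ in autumn, where my figure stands higher.

The flasks give left-handed product at 62.9 % in autumn and left-handed product at 60.3 % in winter, so the forecast stands within its margins, and autumn ends above winter. At the end of autumn, 2.34 % left-handed and 2.68 % right-handed substrate remain. After 150 h left-handed substrate stands at 0 % and right-handed substrate at 0 %, with 66.4 % left-handed product, and the read ratio of 1.97 stands beside my ρ of 1.92.

A neighbouring flask is the autumn flask with 0.13 M of coupling partner, 1.00 equiv to left-handed substrate, which can couple half of the two substrates together, so the partner is the limiting reagent. Since ρ was integrated to consumed substrate, it serves here as an estimate only. I freeze the partner at 0.0650 M, which gives ρ = 2.20, and left-handed product 34.4 % of the substrate charged. The simulation of this neighbouring flask gives 33.8 %, with 2.3 % of the partner and 51 % of the left-handed substrate left.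

(Its constants belong to no real substance; the flask was simulated.)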